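## The problem

Compound 18 is an isoflavone. A 4H-chromen-4-one (rings A and C) carries a 2,4,5-trimethoxyphenyl group (ring B) on C3, a free hydroxyl on C5, a 3-methylbut-2-enyl (prenyl) chain on C6 and a methoxy group on C7. There is no stereocenter, and the only non-aromatic alkene bears two identical methyl groups, so nothing stereochemical has to be set or relayed. The difficulty is regiochemical. Ring A is a phloroglucinol whose three oxygens must end up different (free on C5, methylated on C7, part of ring C on C8a), with the prenyl chain on C6 and not on C8. The prenyl alkene and the C5 hydroxyl beside it are the fragile pair: strong Brønsted or Lewis acids close them to a dimethylchroman, electrophilic metals and oxidants attack the trisubstituted alkene, and hydrogenation is excluded. Ring B is a hydroquinone-type triether and does not tolerate oxidants either. The enabling feature is that ring C hangs on ring A through O1 at C8a and the C4 carbonyl at C4a, two neighbouring carbons, and that C4a has the oxygen-bearing C5 as its other neighbour. An aryne spanning C4a and C8a is therefore polarised by O5 so that a nucleophile enters at C8a and the carbanion appears at C4a. The remaining atoms O1–C2–C3(ring B)–C4 are an enolised formyl arylacetate.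

## Retrosynthesis

**18 from 17.** The last operation makes no skeletal bond. The C5 hydroxyl of 18 is traced to the methoxymethyl ether 17 by cutting the O5–CH2 acetal bond. A free phenol cannot pass through aryne chemistry because phenoxides add to arynes. A methyl ether would need a Lewis acid next to the prenyl chain at the end, a benzyl ether would need hydrogenation, and a silyl ether would fall to fluoride. The acetal survives fluoride and carbanions and leaves with dilute acid, and its oxygen is the group that polarises the aryne. The forward step must free O5 without closing it onto the alkene.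

**17 from 11 and 15.** Ring C is opened at O1–C8a and C4–C4a. This leads to the silyl triflate 11, which is the source of aryne 16, and to the enol ester 15.
- Cutting C3–C1′ instead (cross-coupling on a 3-halochromone) leaves the whole ring A and ring C problem unsolved.
- Cutting O1–C2 and C2–C3 (the deoxybenzoin route) needs a regioselective Lewis-acid acylation of a prenylated phloroglucinol.
- The chosen cut divides the molecule into two halves of similar size, a benzene derivative and an arylacetate, and forms the ring that joins them in one operation.
- The forward reaction must add the enolate oxygen, not the carbon, to C8a and not to C4a, and the aryl anion must reach the ester before it is protonated.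

**15 from 13 and 12.** The C2–C3 bond of the future ring C is cut. Ester 13 is formylated by a formate ester through enolate 14, and 13 is the methyl ester of the purchasable acid 12. The forward steps are a Fischer esterification and a crossed Claisen condensation.

**11 from 10 and 9.** The O–CH2 bond of the acetal and the O–S bond of the triflate are cut in turn, which leads to the silylated diol 9. Its two hydroxyls differ only in their second neighbour, a ring hydrogen for the oxygen on C1 and the prenyl methylene for the oxygen on C3. The forward sequence must triflate the less hindered oxygen first (10) and then cap the hindered one (11).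

**9 from 8, and 8 from 4 and 5.** Diol 9 comes from the bis(carbamate) 8 by cleavage of both carbamoyl–oxygen bonds. The aryl–CH2 bond of the prenyl chain is then cut, leading to the silylated bis(carbamate) 4 and prenyl bromide 5, joined through aryllithium 6 and arylcopper 7. An electrophilic prenylation of a free phloroglucinol would give mixtures of carbon and oxygen alkylation at several sites. In 4 only two ring hydrogens are left and they are equivalent, so the metalation can give only one product.

**4 from 2 and 1.** The carbon–silicon bond is cut, leading to the symmetrical bis(carbamate) 2 through aryllithium 3, and 2 is the bis-carbamoylated form of commercial 5-methoxyresorcinol 1. The hydrogen between the two carbamates is the most acidic on the ring, so silicon goes to the carbon that will become C4a. Because 1 already holds the C7 methoxy group, no methylation step is needed.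

## Roads not taken

**Alternative 1: ring A by benzannulation of a cyclobutenone with an ynol ether.** The cut runs through ring A itself (C5–C6 and C7–C8, with C4a–C5 re-formed). Heating 3-(triisopropylsilyloxy)cyclobut-2-en-1-one A1 with 1-methoxy-5-methylhex-4-en-1-yne A2 would open the cyclobutenone to a vinylketene, add it to the alkyne, and pass through a second ring opening and a six-electron electrocyclisation (Danheiser benzannulation). The product would be 3-methoxy-2-(3-methylbut-2-en-1-yl)-5-(triisopropylsilyloxy)phenol A3.
- Merit: all three oxygens emerge differentiated (free, methylated, silylated) and the prenyl chain is placed by the alkyne substituent, with no organolithium chemistry. In this respect the road is better than the chosen one, which must distinguish two hydroxyls by their steric surroundings in step 5.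
- Weak points: it builds a benzene ring that can be bought. A1 and A2 are not shelf compounds, and A2 is a sensitive ynol ether with a doubly activated methylene. A3 is still far from the isoflavone: an arylacetyl group must be placed between the hydroxyl and the silyloxy group of a prenylated, very electron-rich phenol, and the one-carbon unit must then be added and ring C closed.
- Comparison: the chosen plan offsets its weaker oxygen differentiation with a purchased ring A, two metalations whose sites are fixed by symmetry, and a key step that also attaches ring B and closes ring C.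

**Alternative 2: oxidative 1,2-aryl shift of a chalcone.** The cut is C3–C1′ together with O1–C2. The chalcone (E)-1-(2-hydroxy-4,6-dimethoxyphenyl)-3-(2,4,5-trimethoxyphenyl)prop-2-en-1-one A4 would be treated with Tl(NO3)3 in methanol and trimethyl orthoformate and then with HCl. Ring B moves from the beta to the alpha carbon and the ring A hydroxyl closes on the acetal carbon, giving 5,7-dimethoxy-3-(2,4,5-trimethoxyphenyl)-4H-chromen-4-one A5.
- Merit: A4 comes from one aldol condensation of commercial partners, the rearrangement is the classical entry to isoflavones, and the electron-rich ring B migrates readily. For reaching a bare isoflavone core this road is shorter and rests wholly on known reactions, which the chosen plan cannot claim for its key step.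
- Weak points: trivalent thallium is toxic, is used in stoichiometric amount and attacks trisubstituted alkenes, so the prenyl chain cannot be present. The triether ring B is itself at risk of oxidation. A5 carries a methyl group on O5 and nothing on C6. After selective demethylation, direct prenylation of the 5-hydroxy-7-methoxy system gives C6, C8 and oxygen alkylation. The detour through an O-prenyl ether and sigmatropic shifts delivers either the 1,1-dimethylallyl isomer or the C8 product.
- Comparison: the chosen plan accepts an unproven ring closure, but it fixes the prenyl position and the O5 protection on a simple benzene before ring C exists, and it ends with one mild deprotection.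

**Alternative 3: carbene-catalysed crossed benzoin, then dehydration.** The cut is C3–C4. In 2,4-dimethoxy-3-(3-methylbut-2-en-1-yl)-6-[2-oxo-2-(2,4,5-trimethoxyphenyl)ethoxy]benzaldehyde A6, an N-heterocyclic carbene would turn the aldehyde into a Breslow intermediate that adds to the tethered aryl ketone. The product would be racemic 3-hydroxy-5,7-dimethoxy-6-(3-methylbut-2-en-1-yl)-3-(2,4,5-trimethoxyphenyl)chroman-4-one A7. Loss of water would give 5,7-dimethoxy-6-(3-methylbut-2-en-1-yl)-3-(2,4,5-trimethoxyphenyl)-4H-chromen-4-one A8.
- Merit: the ring closure is catalytic, metal-free and mild, it tolerates the prenyl chain, and intramolecular aldehyde–ketone benzoin reactions to 3-hydroxychromanones are known. Its key step is therefore better precedented than that of the chosen plan, and the overall length would be similar.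
- Weak points: the aldehyde sits between two ortho oxygens and the ketone carries an ortho-methoxylated ring, so both partners are hindered and electron-rich. A stereocenter is made only to be destroyed. The tertiary alcohol A7 must be dehydrated and the O5 methyl of A8 removed with a Lewis acid, both next to the prenyl alkene. Replacing that methyl by an acetal brings back the ring A differentiation problem, now with a formyl group to place as well.
- Comparison: the chosen plan has the larger risk in its key step, but it reaches the correct oxidation level directly and leaves only a dilute-acid deprotection after ring closure.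

Key step: step 9

Assumption: 15 is drawn as its chelated (Z)-enol. This enol, its (E)-isomer and the aldehyde tautomer share one enolate, so the tautomer ratio of the isolated material is taken to be without consequence for step 9.

## Route

Step 1
Reactants: 1 5-methoxyresorcinol (5-methoxybenzene-1,3-diol)
Product: 2 5-methoxy-1,3-phenylene bis(N,N-diethylcarbamate)
Conditions: ClCONEt2 (2.4 equiv), K2CO3, MeCN, reflux
Reagents that add atoms: N,N-diethylcarbamoyl chloride, CCN(CC)C(=O)Cl
Why: Carbamoylation of phenols under carbonate base is routine; both hydroxyls receive the strongest oxygen-based directing group for ortho-lithiation and the ring stays symmetrical, which fixes the sites of the two metalations that follow.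

Step 2
Reactants: 2 5-methoxy-1,3-phenylene bis(N,N-diethylcarbamate)
Product: 4 5-methoxy-2-(trimethylsilyl)-1,3-phenylene bis(N,N-diethylcarbamate), via 2-lithio bis(carbamate) 3 (not isolated)
Conditions: s-BuLi, TMEDA, THF, −78 °C; TMSCl, −78 °C → rt
Reagents that add atoms: chlorotrimethylsilane, C[Si](C)(C)Cl
Why: Directed ortho-metalation; the hydrogen between the two carbamates is flanked by two strong directing groups and should be removed first, and the silyl chloride is added at −78 °C, before the anionic ortho-Fries shift that sets in on warming.

Step 3
Reactants: 4 5-methoxy-2-(trimethylsilyl)-1,3-phenylene bis(N,N-diethylcarbamate); 5 prenyl bromide (1-bromo-3-methylbut-2-ene)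
Product: 8 5-methoxy-4-(3-methylbut-2-en-1-yl)-2-(trimethylsilyl)-1,3-phenylene bis(N,N-diethylcarbamate), via 4-lithio bis(carbamate) 6 (not isolated), via arylcopper species 7 (not isolated)
Conditions: s-BuLi, TMEDA, THF, −78 °C; CuBr·SMe2, −78 → −40 °C; 5, −78 → 0 °C
Reagents that add atoms: none
Why: Second directed ortho-metalation; the two remaining ring hydrogens are equivalent, each between a carbamate and the methoxy group, so only one aryllithium can form. Transmetalation to monovalent copper suppresses the ortho-Fries shift and lets the aryl group displace bromide at the primary carbon of 5, the usual way of making prenylarenes from aryllithiums.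

Step 4
Reactants: 8 5-methoxy-4-(3-methylbut-2-en-1-yl)-2-(trimethylsilyl)-1,3-phenylene bis(N,N-diethylcarbamate)
Product: 9 5-methoxy-4-(3-methylbut-2-en-1-yl)-2-(trimethylsilyl)benzene-1,3-diol
Conditions: LiAlH4, THF, 0 °C → reflux; aq. potassium sodium tartrate work-up
Reagents that add atoms: none
Why: Hydride attack at the carbamate carbonyl releases the aryloxide, a standard way to unmask hindered aryl diethylcarbamates after directed metalation. The medium is basic and the work-up near neutral, so the acid-labile aryl–silicon bond and the prenyl alkene should be untouched.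

Step 5
Reactants: 9 5-methoxy-4-(3-methylbut-2-en-1-yl)-2-(trimethylsilyl)benzene-1,3-diol
Product: 10 3-hydroxy-5-methoxy-4-(3-methylbut-2-en-1-yl)-2-(trimethylsilyl)phenyl trifluoromethanesulfonate
Conditions: PhNTf2 (1.0 equiv), Et3N, CH2Cl2, 0 °C → rt
Reagents that add atoms: N-phenylbis(trifluoromethanesulfonimide), O=S(=O)(N(c1ccccc1)S(=O)(=O)C(F)(F)F)C(F)(F)F
Why: Sulfonylation of a phenol with a bulky triflyl donor; the hydroxyl on C1 has the silyl group on one side only, whereas the hydroxyl on C3 is enclosed by the silyl group and the prenyl methylene, so one equivalent should go to C1. An amine base is used because carbonate bases are known to set off carbon-to-oxygen silyl migration and aryne release in 3-hydroxy-2-silylaryl triflates.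

Step 6
Reactants: 10 3-hydroxy-5-methoxy-4-(3-methylbut-2-en-1-yl)-2-(trimethylsilyl)phenyl trifluoromethanesulfonate
Product: 11 5-methoxy-3-(methoxymethoxy)-4-(3-methylbut-2-en-1-yl)-2-(trimethylsilyl)phenyl trifluoromethanesulfonate
Conditions: MOMCl, iPr2NEt, CH2Cl2, 0 → 40 °C
Reagents that add atoms: chloromethyl methyl ether, COCCl
Why: Alkylation of the remaining phenol with the small, very reactive chloromethyl ether under amine base is standard even for 2,6-disubstituted phenols, and it again avoids a free phenoxide next to the silyl triflate.

Step 7
Reactants: 12 2,4,5-trimethoxyphenylacetic acid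
Product: 13 methyl 2-(2,4,5-trimethoxyphenyl)acetate
Conditions: MeOH, H2SO4 (cat.), reflux
Reagents that add atoms: methanol, CO
Why: Fischer esterification of an unhindered arylacetic acid.

Step 8
Reactants: 13 methyl 2-(2,4,5-trimethoxyphenyl)acetate
Product: 15 methyl (Z)-3-hydroxy-2-(2,4,5-trimethoxyphenyl)prop-2-enoate, via sodium enolate 14 (not isolated)
Conditions: NaH, HCO2Me, THF, 0 °C → rt; aq. HCl to pH 3
Reagents that add atoms: methyl formate, COC=O
Why: Crossed Claisen condensation of an arylacetate with a non-enolisable formate, driven by formation of the stabilised enolate 14; acidification should give the hydrogen-bonded enol.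

Step 9
Reactants: 11 5-methoxy-3-(methoxymethoxy)-4-(3-methylbut-2-en-1-yl)-2-(trimethylsilyl)phenyl trifluoromethanesulfonate; 15 methyl (Z)-3-hydroxy-2-(2,4,5-trimethoxyphenyl)prop-2-enoate
Product: 17 7-methoxy-5-(methoxymethoxy)-6-(3-methylbut-2-en-1-yl)-3-(2,4,5-trimethoxyphenyl)-4H-chromen-4-one, via aryne 16 (not isolated)
Conditions: CsF (4 equiv), THF, 65 °C
Reagents that add atoms: none
Why: Proposed new method: fluoride attacks silicon in 11 and triflate leaves, giving aryne 16 whose strained bond joins the future C4a and C8a; CsF also turns 15 into its cesium enolate. The enolate oxygen is expected to add to C8a, the aryne carbon remote from the acetal oxygen on C5, because that oxygen distorts the aryne and inductively stabilises the carbanion developing at C4a, the pattern established for 3-alkoxybenzynes (bond O1–C8a). The aryl anion at C4a then attacks the cis-disposed methyl ester and expels methoxide, a 6-exo-trig acyl substitution that forms bond C4–C4a and closes ring C as the chromenone. The closest known reaction type is the CsF-induced annulation of arynes with salicylate esters to xanthones, where a phenoxide oxygen is arylated and the resulting aryl anion captures the neighbouring ester; an enolised formylacetate, the vinylogous counterpart of the salicylate, has not been used in this role. The step needs oxygen and not carbon arylation of the ambident enolate; this rests on the fully substituted alpha carbon, shielded by the ortho-methoxylated ring B, and on the chelated U-shaped cesium enolate, which exposes the formyl oxygen and already holds it cis to the ester. THF is chosen, as in the xanthone case, so that ring closure can outrun protonation of the aryl anion. No stereocenter is formed, and the prenyl alkene and the acetal are spectators: an ene reaction within 16 is geometrically impossible and fluoride attacks neither group.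

Step 10
Reactants: 17 7-methoxy-5-(methoxymethoxy)-6-(3-methylbut-2-en-1-yl)-3-(2,4,5-trimethoxyphenyl)-4H-chromen-4-one
Product: 18 5-hydroxy-7-methoxy-6-(3-methylbut-2-en-1-yl)-3-(2,4,5-trimethoxyphenyl)-4H-chromen-4-one
Conditions: 3 M aq. HCl, MeOH, 40 °C
Reagents that add atoms: none
Why: Acid-catalysed acetal methanolysis; an acetal oxygen peri to the C4 carbonyl is cleaved readily by dilute acid, conditions routinely applied to prenylated flavonoids because they are too mild to add the freed hydroxyl or HCl across the trisubstituted alkene. The four aryl methyl ethers are inert.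

## Compound list

1 | 5-methoxyresorcinol (5-methoxybenzene-1,3-diol) | COc1cc(O)cc(O)c1 | starting material
2 | 5-methoxy-1,3-phenylene bis(N,N-diethylcarbamate) | CCN(CC)C(=O)Oc1cc(OC)cc(OC(=O)N(CC)CC)c1 | intermediate
3 | [2,6-bis(diethylcarbamoyloxy)-4-methoxyphenyl]lithium (2-lithio bis(carbamate)) | [Li]c1c(OC(=O)N(CC)CC)cc(OC)cc1OC(=O)N(CC)CC | intermediate
4 | 5-methoxy-2-(trimethylsilyl)-1,3-phenylene bis(N,N-diethylcarbamate) | CCN(CC)C(=O)Oc1cc(OC)cc(OC(=O)N(CC)CC)c1[Si](C)(C)C | intermediate
5 | prenyl bromide (1-bromo-3-methylbut-2-ene) | CC(C)=CCBr | starting material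
6 | [2,4-bis(diethylcarbamoyloxy)-6-methoxy-3-(trimethylsilyl)phenyl]lithium (4-lithio bis(carbamate)) | [Li]c1c(OC)cc(OC(=O)N(CC)CC)c([Si](C)(C)C)c1OC(=O)N(CC)CC | intermediate
7 | [2,4-bis(diethylcarbamoyloxy)-6-methoxy-3-(trimethylsilyl)phenyl]copper (monovalent copper, arylcopper species) | [Cu]c1c(OC)cc(OC(=O)N(CC)CC)c([Si](C)(C)C)c1OC(=O)N(CC)CC | intermediate
8 | 5-methoxy-4-(3-methylbut-2-en-1-yl)-2-(trimethylsilyl)-1,3-phenylene bis(N,N-diethylcarbamate) | CCN(CC)C(=O)Oc1cc(OC)c(CC=C(C)C)c(OC(=O)N(CC)CC)c1[Si](C)(C)C | intermediate
9 | 5-methoxy-4-(3-methylbut-2-en-1-yl)-2-(trimethylsilyl)benzene-1,3-diol | COc1cc(O)c([Si](C)(C)C)c(O)c1CC=C(C)C | intermediate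
10 | 3-hydroxy-5-methoxy-4-(3-methylbut-2-en-1-yl)-2-(trimethylsilyl)phenyl trifluoromethanesulfonate | COc1cc(OS(=O)(=O)C(F)(F)F)c([Si](C)(C)C)c(O)c1CC=C(C)C | intermediate
11 | 5-methoxy-3-(methoxymethoxy)-4-(3-methylbut-2-en-1-yl)-2-(trimethylsilyl)phenyl trifluoromethanesulfonate | COCOc1c(CC=C(C)C)c(OC)cc(OS(=O)(=O)C(F)(F)F)c1[Si](C)(C)C | intermediate
12 | 2,4,5-trimethoxyphenylacetic acid | COc1cc(OC)c(CC(=O)O)cc1OC | starting material
13 | methyl 2-(2,4,5-trimethoxyphenyl)acetate | COC(=O)Cc1cc(OC)c(OC)cc1OC | intermediate
14 | sodium (Z)-3-methoxy-3-oxo-2-(2,4,5-trimethoxyphenyl)prop-1-en-1-olate (sodium enolate) | [Na+].[O-]/C=C(/c1cc(OC)c(OC)cc1OC)C(=O)OC | intermediate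
15 | methyl (Z)-3-hydroxy-2-(2,4,5-trimethoxyphenyl)prop-2-enoate | O/C=C(/c1cc(OC)c(OC)cc1OC)C(=O)OC | intermediate
16 | 1,2-didehydro-5-methoxy-3-(methoxymethoxy)-4-(3-methylbut-2-en-1-yl)benzene (aryne) | COCOC1=C(CC=C(C)C)C(OC)=CC#C1 | intermediate
17 | 7-methoxy-5-(methoxymethoxy)-6-(3-methylbut-2-en-1-yl)-3-(2,4,5-trimethoxyphenyl)-4H-chromen-4-one | COCOc1c(CC=C(C)C)c(OC)cc2occ(-c3cc(OC)c(OC)cc3OC)c(=O)c12 | intermediate
18 | 5-hydroxy-7-methoxy-6-(3-methylbut-2-en-1-yl)-3-(2,4,5-trimethoxyphenyl)-4H-chromen-4-one | COc1cc(OC)c(-c2coc3cc(OC)c(CC=C(C)C)c(O)c3c2=O)cc1OC | target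

## Step count and risks

Total: 10 steps. Longest linear sequence: 8 steps (steps 1 to 6, then 9 and 10). The ring B partner takes 2 steps (7 and 8) before the convergence in step 9.

**Step 9 (key step).** The most likely failure is arylation of the ambident enolate at carbon followed by acyl transfer, a formal insertion of the aryne into the C–CHO bond. Second is protonation of the aryl anion by unreacted enol before it reaches the ester. Arylation of an (E)-configured enolate would give an aryl anion that cannot reach the ester at all. The fallback uses known chemistry, sets out from 11 and 12 and returns at 17.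
- Heating 11 with acid 12 and CsF in THF at 125 °C in a sealed vessel follows the recorded insertion of arynes into the C–O bond of carboxylic acids. The carboxylate oxygen adds to C8a and the acyl group shifts to the aryl anion at C4a. This should give 1-[2-hydroxy-4-methoxy-6-(methoxymethoxy)-5-(3-methylbut-2-en-1-yl)phenyl]-2-(2,4,5-trimethoxyphenyl)ethan-1-one F1.
- Condensation of F1 with N,N-dimethylformamide dimethyl acetal in toluene at 90 °C supplies C2 and closes ring C. This is the classical deoxybenzoin route to isoflavones and gives 17. The same two ring bonds are formed, in two operations.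

**Step 5.** The risk is insufficient discrimination between the two hydroxyls, or a second triflation, since the steric difference lies one atom away from each oxygen. The fallback sets out from 9 and returns at 11.
- A much bulkier electrophile makes the selection: TIPSOTf and 2,6-lutidine in CH2Cl2 at −78 °C should silylate only the open hydroxyl, giving 3-methoxy-2-(3-methylbut-2-en-1-yl)-5-[(triisopropylsilyl)oxy]-6-(trimethylsilyl)phenol F2.
- The hindered phenol is capped with NaH and MOMCl in THF, which is safe here because no triflate is present. This gives triisopropyl[5-methoxy-3-(methoxymethoxy)-4-(3-methylbut-2-en-1-yl)-2-(trimethylsilyl)phenoxy]silane F3.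
- Tetrabutylammonium fluoride in THF at 0 °C removes the oxygen-bound silyl group to give 5-methoxy-3-(methoxymethoxy)-4-(3-methylbut-2-en-1-yl)-2-(trimethylsilyl)phenol F4.
- PhNTf2 and Et3N convert F4, which has a single hydroxyl, into 11.

**Step 3.** The risks are bond formation at the tertiary end of the allyl system (allylic transposition to the 1,1-dimethylallyl isomer) in the copper-mediated substitution, and loss of aryllithium 6 through carbamoyl migration if it warms before transmetalation. The fallback sets out from 4 and returns at 8.
- Compound 4 is metalated as before and carried through 6 and 7, which are alkylated with allyl bromide. Both ends of that electrophile give the same product, 5-methoxy-4-(prop-2-en-1-yl)-2-(trimethylsilyl)-1,3-phenylene bis(N,N-diethylcarbamate) F5.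
- Olefin cross-metathesis of F5 with excess 2-methylbut-2-ene and the second-generation Grubbs catalyst, RuCl2(H2IMes)(PCy3)(=CHPh), in CH2Cl2 at 40 °C turns the allyl group into the prenyl group of 8. This is a standard way of making prenylarenes.

**Step 10.** The risk is acid-promoted addition of the freed C5 hydroxyl, or of HCl, across the prenyl alkene if the acetal needs more forcing conditions than expected. The fallback replaces the acetal by a group that leaves under neutral conditions. It sets out from 10 and returns at 18, and it reuses the annulation of step 9.
- Mitsunobu alkylation of 10 with allyl alcohol, PPh3 and diisopropyl azodicarboxylate in THF avoids a free phenoxide. It should give 5-methoxy-4-(3-methylbut-2-en-1-yl)-3-(prop-2-en-1-yloxy)-2-(trimethylsilyl)phenyl trifluoromethanesulfonate F6.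
- Under the conditions of step 9, F6 and 15 react through 1,2-didehydro-5-methoxy-4-(3-methylbut-2-en-1-yl)-3-(prop-2-en-1-yloxy)benzene F7. The product should be 7-methoxy-6-(3-methylbut-2-en-1-yl)-5-(prop-2-en-1-yloxy)-3-(2,4,5-trimethoxyphenyl)-4H-chromen-4-one F8.
- Pd(PPh3)4 (zerovalent palladium) and morpholine in THF at room temperature transfer the allyl group to the amine and release 18. The trisubstituted prenyl alkene is not engaged.

## Further compounds

F1 | step 9 | 1-[2-hydroxy-4-methoxy-6-(methoxymethoxy)-5-(3-methylbut-2-en-1-yl)phenyl]-2-(2,4,5-trimethoxyphenyl)ethan-1-one | COCOc1c(CC=C(C)C)c(OC)cc(O)c1C(=O)Cc1cc(OC)c(OC)cc1OC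
F2 | step 5 | 3-methoxy-2-(3-methylbut-2-en-1-yl)-5-[(triisopropylsilyl)oxy]-6-(trimethylsilyl)phenol | COc1cc(O[Si](C(C)C)(C(C)C)C(C)C)c([Si](C)(C)C)c(O)c1CC=C(C)C
F3 | step 5 | triisopropyl[5-methoxy-3-(methoxymethoxy)-4-(3-methylbut-2-en-1-yl)-2-(trimethylsilyl)phenoxy]silane | COCOc1c(CC=C(C)C)c(OC)cc(O[Si](C(C)C)(C(C)C)C(C)C)c1[Si](C)(C)C
F4 | step 5 | 5-methoxy-3-(methoxymethoxy)-4-(3-methylbut-2-en-1-yl)-2-(trimethylsilyl)phenol | COCOc1c(CC=C(C)C)c(OC)cc(O)c1[Si](C)(C)C
F5 | step 3 | 5-methoxy-4-(prop-2-en-1-yl)-2-(trimethylsilyl)-1,3-phenylene bis(N,N-diethylcarbamate) | CCN(CC)C(=O)Oc1cc(OC)c(CC=C)c(OC(=O)N(CC)CC)c1[Si](C)(C)C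
F6 | step 10 | 5-methoxy-4-(3-methylbut-2-en-1-yl)-3-(prop-2-en-1-yloxy)-2-(trimethylsilyl)phenyl trifluoromethanesulfonate | C=CCOc1c(CC=C(C)C)c(OC)cc(OS(=O)(=O)C(F)(F)F)c1[Si](C)(C)C
F7 | step 10 | 1,2-didehydro-5-methoxy-4-(3-methylbut-2-en-1-yl)-3-(prop-2-en-1-yloxy)benzene | C=CCOC1=C(CC=C(C)C)C(OC)=CC#C1
F8 | step 10 | 7-methoxy-6-(3-methylbut-2-en-1-yl)-5-(prop-2-en-1-yloxy)-3-(2,4,5-trimethoxyphenyl)-4H-chromen-4-one | C=CCOc1c(CC=C(C)C)c(OC)cc2occ(-c3cc(OC)c(OC)cc3OC)c(=O)c12
A1 | alternative 1 | 3-(triisopropylsilyloxy)cyclobut-2-en-1-one | O=C1C=C(O[Si](C(C)C)(C(C)C)C(C)C)C1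
A2 | alternative 1 | 1-methoxy-5-methylhex-4-en-1-yne | COC#CCC=C(C)C
A3 | alternative 1 | 3-methoxy-2-(3-methylbut-2-en-1-yl)-5-(triisopropylsilyloxy)phenol | COc1cc(O[Si](C(C)C)(C(C)C)C(C)C)cc(O)c1CC=C(C)C
A4 | alternative 2 | (E)-1-(2-hydroxy-4,6-dimethoxyphenyl)-3-(2,4,5-trimethoxyphenyl)prop-2-en-1-one | COc1cc(O)c(C(=O)/C=C/c2cc(OC)c(OC)cc2OC)c(OC)c1
A5 | alternative 2 | 5,7-dimethoxy-3-(2,4,5-trimethoxyphenyl)-4H-chromen-4-one | COc1cc(OC)c2c(=O)c(-c3cc(OC)c(OC)cc3OC)coc2c1
A6 | alternative 3 | 2,4-dimethoxy-3-(3-methylbut-2-en-1-yl)-6-[2-oxo-2-(2,4,5-trimethoxyphenyl)ethoxy]benzaldehyde | COc1cc(OCC(=O)c2cc(OC)c(OC)cc2OC)c(C=O)c(OC)c1CC=C(C)C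
A7 | alternative 3 | racemic 3-hydroxy-5,7-dimethoxy-6-(3-methylbut-2-en-1-yl)-3-(2,4,5-trimethoxyphenyl)chroman-4-one | COc1cc2OCC(O)(c3cc(OC)c(OC)cc3OC)C(=O)c2c(OC)c1CC=C(C)C
A8 | alternative 3 | 5,7-dimethoxy-6-(3-methylbut-2-en-1-yl)-3-(2,4,5-trimethoxyphenyl)-4H-chromen-4-one | COc1cc2occ(-c3cc(OC)c(OC)cc3OC)c(=O)c2c(OC)c1CC=C(C)C
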